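Chains cannot begin from initiator that impurity has already taken, and that is how I read the amber run: its impurity charge of 0.47 mM stands above its initiator charge of 0.37 mM, and its last reading, 0.4% at 48.0 h, lies within the scatter of zero.

| setting | green | amber | south-west | north-east |
|---|---|---|---|---|
| free monomer | 0.037 M | 0.037 M | 0.037 M | 0.037 M |
| transfer agent | 1.11 mM | 1.11 mM | 1.11 mM | 1.11 mM |
| initiator | 0.37 mM | 0.37 mM | 0.37 mM | 0.37 mM |
| impurity | 0.15 mM | 0.47 mM | 0.30 mM | 0.10 mM |
| remark | run made earlier | run made earlier |  |  |
| time |  |  | 3.0 d | 3.0 d |

| green: time / h | green: monomer in chains / % | amber: time / h | amber: monomer in chains / % |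
|---|---|---|---|
| 4.00 | 2.4 | 4.00 | 0 |
| 8.00 | 8.1 | 8.00 | 0 |
| 15.0 | 23.0 | 15.0 | 0 |
| 25.0 | 37.6 | 25.0 | 0.8 |
| 48.0 | 61.1 | 48.0 | 0.4 |

(standard deviation of a reading: 1 percentage point)

- which of the two ends with the longer chains by the average number of monomer units in a chain (chains begun, living or dead) ("neither" if they lie within 10%) (south-west / north-east / neither)
- average number of monomer units in a chain (chains begun, living or dead) at the end, south-west
- average number of monomer units in a chain (chains begun, living or dead) at the end, north-east

- the average divides the monomer in chains by the number of chains begun, living and dead together
- the numbers in the tables scatter by 1 percentage point (one standard deviation)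
- the earlier runs do not show the number of chains; that part of a forecast is a guess

The initiator charge minus the impurity charge, 0.220 mM in green, 0.0700 mM in south-west and 0.270 mM in north-east, is the quantity I carry, the surplus initiator, and I take it as the number of chains begun. If free monomer goes into chains at a rate proportional to what is left, the logarithm of its remaining fraction falls in a straight line, and the last two green readings give a slope of 0.0205 h⁻¹. I scale that slope by surplus and set the lag aside, so over 3.0 d I get 37.5% in chains for south-west and 83.7% for north-east. Dividing the monomer in chains by the surplus gives lengths of 198 for south-west and 115 for north-east, so I commit to south-west as the longer. The weak link is the count, which the earlier runs do not show, so I reforge it as an open guess: I let the transfer agent end chains without beginning any.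

The forecast differs from my reckoning: it says north-east, with 10 for south-west and 22 for north-east, on the ground “Assuming the transfer agent is fully used”.

The flask gives south-west as the longer, with 190 for south-west and 115 for north-east.

    free monomer + initiator → living end + monomer in chains (k = 2.60 M⁻¹ h⁻¹)
    free monomer + living end → monomer in chains + living end, rate k2*[living end]*[free monomer] (k = 170 M⁻¹ h⁻¹)
    living end + transfer agent → dead chain (kL = 16.0 M⁻¹ h⁻¹)
    initiator + impurity → spent initiator (k = 63000 M⁻¹ h⁻¹)

At the charges of north-east, each initiator is taken by impurity at 6.30 h⁻¹ and by free monomer at 0.0962 h⁻¹, a ratio of 65.5. At 3.00 d in north-east, living end and dead chain together come to 0.261 mM and the initiator still there to 0.00920 mM, against a surplus of 0.270 mM. In the neighbour of north-east charged with 0.015 M of free monomer, which has the same surplus, 14% of the initiator remains at the end, so the surplus less that remainder is 0.220 mM, and its 72.1% in chains over that count is an average of 49.2 units per chain.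

Readings and results are calculated for substances that don't exist; noise was put on by code.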